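I decide to follow Q through one number, the first-order constant with which it falls, and to reach that number by going round the two things it depends on, free [L] and [Z].

Q 0.10 M; X 48 mM (held); L 5.0 mM; time 1.0 min

    X ⇌ Z, rate k1*(csat - [Z]) (k1 = 0.90 /s, csat = 48 mM)
    Q + Z + L → L + J (k2 = 94 /M²/s)
    2 Z → Z2 (k3 = 1.3 /M/s)
    L + L ⇌ L2 (K4 = 230 /M, k4 = 20 /M/s)

- amount of J at 1.0 min, in percent of the Q charged
- concentration of Z in solution at 1.0 min, in percent of saturation

- two of one species on the left: rate k times its square, two consumed each time
- at the start none of Z is dissolved
- run time (flask): 1.0 min

In the first seconds two things happen at once. Z starts from nothing and dissolves with a time of 1.11 s, while L pairs into L2. Each L2 holds two L, so with 230 /M the charge of 5.0 mM splits to give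

free [L] = 2.38 mM, or 47.6% of the charge.

The pairing relaxes in about 3.60 s. Both times are short against the run of 60 s, so as an approximation I use the later levels of [Z] and free [L] from the start.

In the middle, transfer balances the two drains on Z. I put [Z] = 48 mM into the loss to Z2, then put the answer back with the Q step added at charged [Q]:

first round: [Z] = 41.3 mM

second round: [Z] = 42.0 mM

At that level the loss to Z2 takes 4.59 mM/s and the Q step 0.942 mM/s, so Z2 is the larger drain. Toward the end falling [Q] trims the smaller drain, and I hold [Z] fixed. Then

k = 0.00942 /s,

the pseudo-first-order constant of Q, its rate constant times [Z] times free [L]. This gives y = 43.2% and sat = 87.5%.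

The forecast says 43% (from 40% to 46%) and 88% (from 86% to 90%), holding that “gas transfer holds Z at a quasi-steady level”. My own figures are 43.2% and 87.5%, reached by a like route, so neither reckoning checks the other.

The flask gives y = 44.1% and sat = 88.0%. With the other charges and the time held, its y moves by 5 points when its charge of L goes down to 3.92 mM or up to 6.32 mM. Read from its y, the constant averaged over the run is 0.00969 /s, beside my 0.00942 /s. I carry the constant to the second flask, charged with 0.020 M of L, keeping my [Z]: free [L] becomes 5.60 mM, the constant 0.0221 /s, and y 73.4%; that flask gives 73.7%.

Its constants are invented; the run is a simulation.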